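**Assumption:** the SMILES has no stereodescriptor and no stereocentre; the only stereogenic element is the hindered 6,8'-biaryl axis, which is unspecified. The route therefore gives the compound as drawn, as the racemic atropisomer pair, and no step sets a stereocentre.

## Retrosynthetic overview

1. Target ⇐ CAN oxidative demethylation of a bis(1,4-dimethoxy)binaphthol; both quinones are unveiled last and both OEt groups are carried from the start.
2. Binaphthol ⇐ intramolecular aldol condensation of an aryl benzyl ketone onto an ortho-acetonyl ketone. This closes the OH/CH3 ring of the 6-linked unit and creates the hindered 6,8' aryl–aryl bond in the same event (key step).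
3. That 1,5-diketone ⇐ Pd α-arylation of an acetophenone (acetonyl masked as a dioxolane) with a fully built naphthyl bromide (convergent union through an sp3 carbon).
4. Naphthyl bromide ⇐ an earlier intramolecular aldol benzannulation of an ortho-acetyl/acetonyl arene. Both acetyl/acetonyl arenes ⇐ Claisen rearrangement and Wacker oxidation of two regioisomeric ethoxy-dihydroxyacetophenones, each made from ethylvanillin.
5. Ring order: the two ethylvanillin rings (future quinone rings) → benzenoid ring of the 8'-linked unit → union → benzenoid ring of the 6-linked unit → both quinones.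

## Arm A: ketone partner (6-linked, 3-ethoxy unit)

**Step 1**
Reactants: 1 ethylvanillin (3-ethoxy-4-hydroxybenzaldehyde)
Product: 2 3-bromo-5-ethoxy-4-hydroxybenzaldehyde
Conditions: Br2 (1.05 equiv), NaOAc, AcOH, rt
Reagents that add atoms: bromine, BrBr
Why: Electrophilic aromatic bromination goes to the only free position ortho to the phenol, so monobromination is regiospecific.

**Step 2**
Reactants: 2 3-bromo-5-ethoxy-4-hydroxybenzaldehyde
Product: 3 3-acetyl-5-ethoxy-4-hydroxybenzaldehyde
Conditions: CH2=C(OEt)SnBu3, Pd(PPh3)4 (5 mol %), toluene, 100 °C; then 2 M HCl, THF, rt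
Reagents that add atoms: tributyl(1-ethoxyvinyl)stannane, CCCC[Sn](CCCC)(CCCC)C(=C)OCC (two carbons); water, O (carbonyl oxygen)
Why: Stille coupling with an acetyl-anion equivalent, then enol-ether hydrolysis, installs the methyl ketone ortho to the phenol and tolerates the aldehyde and free OH.

**Step 3**
Reactants: 3 3-acetyl-5-ethoxy-4-hydroxybenzaldehyde
Product: 4 1-(3-ethoxy-2,5-dihydroxyphenyl)ethanone
Conditions: 30 % H2O2 (1.1 equiv), 1 M NaOH, 0 °C → rt; Na2S2O4/HCl work-up
Reagents that add atoms: hydrogen peroxide, OO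
Why: In this Dakin oxidation the aldehyde para to the phenoxide adds hydroperoxide and undergoes aryl migration much faster than the ortho methyl ketone, so only CHO is replaced by OH.

**Step 4**
Reactants: 4 1-(3-ethoxy-2,5-dihydroxyphenyl)ethanone
Product: 5 1-[5-(allyloxy)-3-ethoxy-2-hydroxyphenyl]ethanone
Conditions: allyl bromide (1.05 equiv), K2CO3, acetone, reflux
Reagents that add atoms: allyl bromide, C=CCBr
Why: Williamson etherification is selective for the 5-OH because the 2-OH is hydrogen-bonded to the acetyl carbonyl and flanked by OEt.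

**Step 5**
Reactants: 5 1-[5-(allyloxy)-3-ethoxy-2-hydroxyphenyl]ethanone
Product: 6 1-(2-allyl-5-ethoxy-3,6-dihydroxyphenyl)ethanone
Conditions: PhNEt2, 200 °C, Ar
Reagents that add atoms: none
Why: Aromatic Claisen [3,3] rearrangement goes to the ortho carbon between the ether oxygen and the chelated acetyl (the established preference of 5-allyloxy-2-hydroxyacetophenones) and away from the position next to OEt.

**Step 6**
Reactants: 6 1-(2-allyl-5-ethoxy-3,6-dihydroxyphenyl)ethanone
Product: 7 1-(2-allyl-5-ethoxy-3,6-dimethoxyphenyl)ethanone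
Conditions: MeI (4 equiv), K2CO3, DMF, 50 °C, N2
Reagents that add atoms: iodomethane, CI
Why: Double Williamson O-methylation caps both hydroquinone oxygens as the latent quinone.

**Step 7**
Reactants: 7 1-(2-allyl-5-ethoxy-3,6-dimethoxyphenyl)ethanone
Product: 8 1-(2-acetyl-4-ethoxy-3,6-dimethoxyphenyl)propan-2-one
Conditions: PdCl2 (10 mol %), CuCl (1 equiv), O2 (1 atm), DMF/H2O 7:1, rt
Reagents that add atoms: water, O (O2 is the terminal oxidant)
Why: Tsuji–Wacker oxidation converts the terminal allyl alkene into the Markovnikov methyl ketone.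

**Step 8**
Reactants: 8 1-(2-acetyl-4-ethoxy-3,6-dimethoxyphenyl)propan-2-one
Product: 9 1-{3-ethoxy-2,5-dimethoxy-6-[(2-methyl-1,3-dioxolan-2-yl)methyl]phenyl}ethanone
Conditions: (TMSOCH2)2 (1.2 equiv), TMSOTf (5 mol %), CH2Cl2, −78 → −20 °C; Et3N quench
Reagents that add atoms: 1,2-bis(trimethylsilyloxy)ethane, C[Si](C)(C)OCCO[Si](C)(C)C
Why: Noyori ketalisation protects the unhindered dialkyl ketone in preference to the di-ortho-substituted aryl ketone, which leaves the acetyl as the only enolisable carbonyl and blocks premature cyclisation.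

## Arm B: naphthyl bromide (8'-linked, 2-ethoxy unit)

**Step 9**
Reactants: 1 ethylvanillin
Product: 10 2-ethoxybenzene-1,4-diol
Conditions: 30 % H2O2, 1 M NaOH, 0 °C → rt; Na2S2O4/HCl work-up
Reagents that add atoms: hydrogen peroxide, OO
Why: Dakin oxidation of a para-hydroxybenzaldehyde gives the hydroquinone, as in the vanillin to methoxyhydroquinone conversion.

**Step 10**
Reactants: 10 2-ethoxybenzene-1,4-diol
Product: 11 1-(4-ethoxy-2,5-dihydroxyphenyl)ethanone
Conditions: AcOH, BF3·OEt2, 90 °C
Reagents that add atoms: acetic acid, CC(=O)O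
Why: Friedel–Crafts acylation with BF3/AcOH enters para to OEt and ortho to OH, the most activated position, as with methoxyhydroquinone.

**Step 11**
Reactants: 11 1-(4-ethoxy-2,5-dihydroxyphenyl)ethanone
Product: 12 1-[5-(allyloxy)-4-ethoxy-2-hydroxyphenyl]ethanone
Conditions: allyl bromide (1.05 equiv), K2CO3, acetone, reflux
Reagents that add atoms: allyl bromide, C=CCBr
Why: Williamson etherification alkylates only the 5-OH because the 2-OH is chelated to the acetyl group.

**Step 12**
Reactants: 12 1-[5-(allyloxy)-4-ethoxy-2-hydroxyphenyl]ethanone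
Product: 13 1-(2-allyl-4-ethoxy-3,6-dihydroxyphenyl)ethanone
Conditions: PhNEt2, 200 °C, Ar
Reagents that add atoms: none
Why: The aromatic Claisen rearrangement is regiospecific because the other ortho carbon carries OEt and the para carbon is oxygenated.

**Step 13**
Reactants: 13 1-(2-allyl-4-ethoxy-3,6-dihydroxyphenyl)ethanone
Product: 14 1-(2-allyl-4-ethoxy-3,6-dimethoxyphenyl)ethanone
Conditions: MeI (4 equiv), K2CO3, DMF, 50 °C, N2
Reagents that add atoms: iodomethane, CI
Why: Double Williamson O-methylation gives the hydroquinone dimethyl ether.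

**Step 14**
Reactants: 14 1-(2-allyl-4-ethoxy-3,6-dimethoxyphenyl)ethanone
Product: 15 1-(2-acetyl-5-ethoxy-3,6-dimethoxyphenyl)propan-2-one
Conditions: PdCl2 (10 mol %), CuCl (1 equiv), O2, DMF/H2O 7:1, rt
Reagents that add atoms: water, O
Why: Tsuji–Wacker oxidation gives the methyl ketone of the 1,5-diketone.

**Step 15**
Reactants: 15 1-(2-acetyl-5-ethoxy-3,6-dimethoxyphenyl)propan-2-one
Product: 16 6-ethoxy-5,8-dimethoxy-3-methylnaphthalen-1-ol
Conditions: KOH (2 equiv), MeOH, reflux, N2; acidic work-up
Reagents that add atoms: none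
Why: In this intramolecular aldol condensation the aryl methyl ketone enolate attacks the more electrophilic dialkyl ketone in a six-membered closure, and dehydration with tautomerisation aromatises to the 3-methyl-1-naphthol.

**Step 16**
Reactants: 16 6-ethoxy-5,8-dimethoxy-3-methylnaphthalen-1-ol
Product: 17 4-bromo-6-ethoxy-5,8-dimethoxy-3-methylnaphthalen-1-ol
Conditions: NBS (1.0 equiv), MeCN, −20 → 0 °C
Reagents that add atoms: N-bromosuccinimide, O=C1CCC(=O)N1Br
Why: Electrophilic bromination of a 1-naphthol in MeCN is para (α) selective, helped by the peri OH···OMe hydrogen bond that disfavours ortho delivery and by the naphthol ring being more activated than the ether ring.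

**Step 17**
Reactants: 17 4-bromo-6-ethoxy-5,8-dimethoxy-3-methylnaphthalen-1-ol
Product: 18 1-bromo-7-ethoxy-5,8-dimethoxy-4-(methoxymethoxy)-2-methylnaphthalene
Conditions: NaH, MOMCl, THF/DMF, 0 °C → rt
Reagents that add atoms: chloromethyl methyl ether, COCCl
Why: O-alkylation to the MOM acetal gives a base-stable, acid-labile protecting group for the naphthol.

## Union and endgame

**Step 18**
Reactants: 9 1-{3-ethoxy-2,5-dimethoxy-6-[(2-methyl-1,3-dioxolan-2-yl)methyl]phenyl}ethanone (1.3 equiv); 18 1-bromo-7-ethoxy-5,8-dimethoxy-4-(methoxymethoxy)-2-methylnaphthalene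
Product: 19 1-{3-ethoxy-2,5-dimethoxy-6-[(2-methyl-1,3-dioxolan-2-yl)methyl]phenyl}-2-[7-ethoxy-5,8-dimethoxy-4-(methoxymethoxy)-2-methylnaphthalen-1-yl]ethanone
Conditions: Pd2(dba)3 (2.5 mol %), XPhos (6 mol %), NaOt-Bu (2.2 equiv), toluene, 90 °C
Reagents that add atoms: none
Why: Pd-catalysed ketone α-arylation (Buchwald–Hartwig type) uses the only enolisable site of 9, stops at monoarylation because the bromide is di-ortho-substituted, and makes the future biaryl bond as a C(sp3)–C(sp2) bond.

**Step 19**
Reactants: 19 (ketal/MOM-protected aryl naphthylmethyl ketone)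
Product: 20 1-[3-ethoxy-2,5-dimethoxy-6-(2-oxopropyl)phenyl]-2-(7-ethoxy-4-hydroxy-5,8-dimethoxy-2-methylnaphthalen-1-yl)ethanone
Conditions: 3 M HCl, THF, 50 °C
Reagents that add atoms: water, O (regenerated ketone oxygen)
Why: Aqueous acid hydrolyses the dioxolane and the phenolic MOM acetal together, and any early cyclisation leads to the same product as step 20.

**Step 20 (key step)**
Reactants: 20 (1,5-diketone)
Product: 21 7,7'-diethoxy-5,5',8,8'-tetramethoxy-2,3'-dimethyl-[1,2'-binaphthalene]-1',4-diol (racemic axis)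
Conditions: KOH (3 equiv), degassed MeOH/THF, 60 °C; acidic work-up
Reagents that add atoms: none
Why: In this intramolecular aldol condensation the doubly activated ArC(=O)CH2Ar' enolate attacks the pendant methyl ketone in a six-membered closure, and dehydration with aromatisation gives the 2-aryl-3-methyl-1-naphthol, so the tetra-ortho-substituted biaryl bond is formed by ring construction.

**Step 21**
Reactants: 21 (binaphthol)
Product: 22 2,3'-diethoxyisodiospyrin (target)
Conditions: CAN (5 equiv), MeCN/H2O 3:1, 0 °C, 20 min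
Reagents that add atoms: water, O (quinone oxygens; four MeOH are lost)
Why: CAN oxidative demethylation converts each electron-rich 2-ethoxy-1,4-dimethoxy ring into the para-quinone with OEt retained, and each peri-OH becomes chelated and deactivated once its quinone forms.

## Compound list

1 | ethylvanillin (3-ethoxy-4-hydroxybenzaldehyde) | CCOc1cc(C=O)ccc1O | starting material
2 | 3-bromo-5-ethoxy-4-hydroxybenzaldehyde | CCOc1cc(C=O)cc(Br)c1O | intermediate
3 | 3-acetyl-5-ethoxy-4-hydroxybenzaldehyde | CCOc1cc(C=O)cc(C(C)=O)c1O | intermediate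
4 | 1-(3-ethoxy-2,5-dihydroxyphenyl)ethanone | CCOc1cc(O)cc(C(C)=O)c1O | intermediate
5 | 1-[5-(allyloxy)-3-ethoxy-2-hydroxyphenyl]ethanone | CCOc1cc(OCC=C)cc(C(C)=O)c1O | intermediate
6 | 1-(2-allyl-5-ethoxy-3,6-dihydroxyphenyl)ethanone | CCOc1cc(O)c(CC=C)c(C(C)=O)c1O | intermediate
7 | 1-(2-allyl-5-ethoxy-3,6-dimethoxyphenyl)ethanone | CCOc1cc(OC)c(CC=C)c(C(C)=O)c1OC | intermediate
8 | 1-(2-acetyl-4-ethoxy-3,6-dimethoxyphenyl)propan-2-one | CCOc1cc(OC)c(CC(C)=O)c(C(C)=O)c1OC | intermediate
9 | 1-{3-ethoxy-2,5-dimethoxy-6-[(2-methyl-1,3-dioxolan-2-yl)methyl]phenyl}ethanone | CCOc1cc(OC)c(CC2(C)OCCO2)c(C(C)=O)c1OC | intermediate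
10 | 2-ethoxybenzene-1,4-diol | CCOc1cc(O)ccc1O | intermediate
11 | 1-(4-ethoxy-2,5-dihydroxyphenyl)ethanone | CCOc1cc(O)c(C(C)=O)cc1O | intermediate
12 | 1-[5-(allyloxy)-4-ethoxy-2-hydroxyphenyl]ethanone | CCOc1cc(O)c(C(C)=O)cc1OCC=C | intermediate
13 | 1-(2-allyl-4-ethoxy-3,6-dihydroxyphenyl)ethanone | CCOc1cc(O)c(C(C)=O)c(CC=C)c1O | intermediate
14 | 1-(2-allyl-4-ethoxy-3,6-dimethoxyphenyl)ethanone | CCOc1cc(OC)c(C(C)=O)c(CC=C)c1OC | intermediate
15 | 1-(2-acetyl-5-ethoxy-3,6-dimethoxyphenyl)propan-2-one | CCOc1cc(OC)c(C(C)=O)c(CC(C)=O)c1OC | intermediate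
16 | 6-ethoxy-5,8-dimethoxy-3-methylnaphthalen-1-ol | CCOc1cc(OC)c2c(O)cc(C)cc2c1OC | intermediate
17 | 4-bromo-6-ethoxy-5,8-dimethoxy-3-methylnaphthalen-1-ol | CCOc1cc(OC)c2c(O)cc(C)c(Br)c2c1OC | intermediate
18 | 1-bromo-7-ethoxy-5,8-dimethoxy-4-(methoxymethoxy)-2-methylnaphthalene | CCOc1cc(OC)c2c(OCOC)cc(C)c(Br)c2c1OC | intermediate
19 | 1-{3-ethoxy-2,5-dimethoxy-6-[(2-methyl-1,3-dioxolan-2-yl)methyl]phenyl}-2-[7-ethoxy-5,8-dimethoxy-4-(methoxymethoxy)-2-methylnaphthalen-1-yl]ethanone | CCOc1cc(OC)c(CC2(C)OCCO2)c(C(=O)Cc2c(C)cc(OCOC)c3c(OC)cc(OCC)c(OC)c23)c1OC | intermediate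
20 | 1-[3-ethoxy-2,5-dimethoxy-6-(2-oxopropyl)phenyl]-2-(7-ethoxy-4-hydroxy-5,8-dimethoxy-2-methylnaphthalen-1-yl)ethanone | CCOc1cc(OC)c(CC(C)=O)c(C(=O)Cc2c(C)cc(O)c3c(OC)cc(OCC)c(OC)c23)c1OC | intermediate
21 | 7,7'-diethoxy-5,5',8,8'-tetramethoxy-2,3'-dimethyl-[1,2'-binaphthalene]-1',4-diol (racemic axis) | CCOc1cc(OC)c2cc(C)c(-c3c(C)cc(O)c4c(OC)cc(OCC)c(OC)c34)c(O)c2c1OC | intermediate
22 | 2,3'-diethoxyisodiospyrin (no stereocentres; racemic axis) | CCOC1=CC(=O)c2cc(C)c(-c3c(C)cc(O)c4c3C(=O)C(OCC)=CC4=O)c(O)c2C1=O | target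

## Summary

**Total steps:** 21 (arm A 8, arm B 9, union and endgame 4).

**Longest linear sequence:** 13 steps (steps 9–17, then 18–21), which is 13/21 ≈ 0.62 of the total. The other arm is 8 + 4 = 12.

**Steps most likely to fail, each with a fallback:**

- **Step 18** (α-arylation with the ortho/peri-hindered, electron-rich bromide 18). Fallback: abandon the sp3 union. Cyclise 8 with KOH (the same aldol benzannulation) to 7-ethoxy-5,8-dimethoxy-3-methylnaphthalen-1-ol, brominate ortho to OH (NBS, cat. i-Pr2NH), MOM-protect, Miyaura-borylate, and join to 18 by Suzuki–Miyaura coupling (Pd/SPhos). The biaryl bond is then made by cross-coupling after both naphthalenes exist.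
- **Step 16** (para versus ortho bromination of naphthol 16). Fallback: replace direct halogenation with azo coupling (PhN2+, para-specific for 1-naphthols), reduce with Na2S2O4 to the 4-aminonaphthol, MOM-protect, and convert to the bromide by Sandmeyer reaction (t-BuONO, CuBr2).
- **Step 20** (aldol closure that builds the tetra-ortho-substituted biaryl; the bulky enolate may be slow). Fallback: skip step 19. Convert the benzyl ketone of 19 into its silyl enol ether (TMSOTf, Et3N) and close the ring by TiCl4-mediated Mukaiyama addition to the dioxolane, then eliminate, aromatise and remove the MOM group with acid.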